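**Retrosynthetic overview**
- The strategy rests on the cis C5 (5-phenylpentyl) and C8 (oxygen) substituents that flank the C4a–C8a bond of the carbocyclic ring B (C4a, C5, C6, C7, C8, C8a).
- Ring B is made first: a [4+2] disconnection of C4a–C5 and C8–C8a gives a (1E,3E)-1-silyloxy-4-(5-phenylpentyl)butadiene (C5–C8) and methyl (E)-3-nitroacrylate, whose ester carbon becomes C4 and whose nitro nitrogen becomes N1.
- Ring A (N1, C2, C3, C4, C4a, C8a) is made second: N1–C2 by aza-Michael addition of the reduced nitro group to a 1-methoxyallenyl ketone, C3–C4 from a Weinreb amide and 1-lithio-1-methoxyallene, then dehydrogenation across C4a–C8a.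
- The diene comes from (Z)-9-phenylnon-2-enal (prop-2-yn-1-ol plus (6-bromohexyl)benzene); the dienophile comes from methyl acrylate.
- The last step frees the C8 hydroxyl.

Key step: step 7

**Remarks on the chemistry**
- Atom labels C2–C8a refer to the quinolinone numbering of the target.
- The facial sense of the squaramide cannot be predicted with confidence; screening is to show which enantiomer is needed.
- O8 carries a triisopropylsilyl group because it must survive a Grignard base, an organolithium and trifluoroacetic acid, and a bulky silanolate leaves less readily from a nitronate.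
- The diene is made from the (Z)-enal, because γ-deprotonative silylation of the (E)-enal is expected to favour the unwanted 3Z diene.
- (6-Bromohexyl)benzene and methoxyallene are taken as catalogue chemicals.

**Step 1**
Reactants: 1 prop-2-yn-1-ol; 2 (6-bromohexyl)benzene
Product: 4 9-phenylnon-2-yn-1-ol, via dilithiated propargyl alcohol 3 (not isolated)
Conditions: n-BuLi (2.1 equiv), THF–DMPU, −78 °C → rt; then H2O
Reagents that add atoms: none
Why: Acetylide alkylation: in 3 the acetylide carbon is far more nucleophilic than the lithium alkoxide in THF–DMPU, so the primary bromide is displaced by SN2 attack at carbon.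

**Step 2**
Reactants: 4 9-phenylnon-2-yn-1-ol
Product: 5 (Z)-9-phenylnon-2-en-1-ol
Conditions: H2 (1 atm), Pd/CaCO3 poisoned with Pb(OAc)2, quinoline, EtOAc, rt
Reagents that add atoms: none
Why: Lindlar semi-hydrogenation: syn delivery of one equivalent of hydrogen on the poisoned palladium surface should stop at the (Z)-alkene and leave the benzene ring untouched.

**Step 3**
Reactants: 5 (Z)-9-phenylnon-2-en-1-ol
Product: 6 (Z)-9-phenylnon-2-enal
Conditions: TEMPO (10 mol %), PhI(OAc)2, CH2Cl2, rt
Reagents that add atoms: none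
Why: Oxoammonium (TEMPO) oxidation of a primary allylic alcohol under neutral, base-free conditions, chosen because this reaction type is used to make (Z)-enals without Z to E isomerisation or over-oxidation.

**Step 4**
Reactants: 6 (Z)-9-phenylnon-2-enal
Product: 7 triisopropyl{[(1E,3E)-9-phenylnona-1,3-dien-1-yl]oxy}silane
Conditions: i-Pr3SiOTf, Et3N, CH2Cl2, −78 → −20 °C
Reagents that add atoms: triisopropylsilyl trifluoromethanesulfonate, CC(C)[Si](C(C)C)(C(C)C)OS(=O)(=O)C(F)(F)F
Why: Vinylogous enol silylation of an enal (γ-deprotonation of its O-silyl oxocarbenium ion): the s-trans enal gives the 1E enol ether, and in the (Z)-enal allylic 1,3-strain between the formyl carbon and C4 keeps the chain on the outside during deprotonation, so the new C3=C4 bond should be E.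

**Step 5**
Reactants: 8 methyl acrylate
Product: 9 methyl 2-iodo-3-nitropropanoate (racemic)
Conditions: N2O4, I2, Et2O, 0 °C
Reagents that add atoms: dinitrogen tetroxide, [O-][N+](=O)[N+](=O)[O-]; iodine, II
Why: Iodonitration of an acrylate: nitryl iodide formed from N2O4 and I2 adds across the double bond with the nitro group on the β-carbon and iodine on the α-carbon.

**Step 6**
Reactants: 9 methyl 2-iodo-3-nitropropanoate
Product: 10 methyl (E)-3-nitroacrylate
Conditions: NaOAc (anhydrous), Et2O, 0 °C → rt
Reagents that add atoms: none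
Why: Dehydroiodination of the E1cB type with the weak base acetate should give the conjugated nitroalkene as its more stable (E)-isomer.

**Step 7**
Reactants: 7 triisopropyl{[(1E,3E)-9-phenylnona-1,3-dien-1-yl]oxy}silane; 10 methyl (E)-3-nitroacrylate
Product: 11 methyl (1R,2S,5R,6S)-6-nitro-2-(5-phenylpentyl)-5-[(triisopropylsilyl)oxy]cyclohex-3-ene-1-carboxylate (chain, silyloxy and nitro groups mutually cis, ester trans to them)
Conditions: 3-{[3,5-bis(trifluoromethyl)phenyl]amino}-4-{[1-(naphthalen-1-yl)ethyl]amino}cyclobut-3-ene-1,2-dione (10 mol %, whichever enantiomer leads to 11 as drawn), CH2Cl2–toluene, −78 → −40 °C, no base; chromatography on neutral silica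
Reagents that add atoms: none
Why: Proposed new method: the two N–H bonds of the squaramide should bind the nitro oxygens of 10, lower its LUMO and screen one enantioface, so that 7 adds in a concerted, asynchronous normal-demand [4+2] cycloaddition; the closest known reactions are the thermal Diels–Alder additions of 3-nitroacrylates to 1-oxygenated dienes and the hydrogen-bond-donor-catalysed enantioselective cycloadditions of nitroalkenes to cyclopentadienes. Ring B closes by intermolecular [4+2] cycloaddition, the bonds C4a–C5 and C8–C8a forming suprafacially on both partners. C5 and C8 become cis because both diene double bonds are E, C8a carries its nitro group cis to both through the nitro-endo transition state, C4a is trans to C8a because the dienophile is E, and the absolute configuration comes from the catalyst-shielded face of 10. The step needs nitro-directed orientation (secured by the stronger nitro acceptor and the larger HOMO coefficient at the alkyl-bearing diene terminus), nitro-endo addition, one dienophile face, and absence of base so that a nitronate cannot expel silanolate. Because the ester-endo adduct formed on the same dienophile face carries the opposite configuration at C5 and C8, it is removed by chromatography before C4a and C8a are flattened.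

**Step 8**
Reactants: 11 methyl (1R,2S,5R,6S)-6-nitro-2-(5-phenylpentyl)-5-[(triisopropylsilyl)oxy]cyclohex-3-ene-1-carboxylate
Product: 13 methyl (1R,2S,3R,6S)-2-[(tert-butoxycarbonyl)amino]-6-(5-phenylpentyl)-3-[(triisopropylsilyl)oxy]cyclohexane-1-carboxylate, via primary amine 12 (not isolated)
Conditions: H2 (4 bar), Raney Ni (washed neutral), Boc2O, MeOH, rt
Reagents that add atoms: di-tert-butyl dicarbonate, CC(C)(C)OC(=O)OC(=O)OC(C)(C)C
Why: Heterogeneous hydrogenation: Raney Ni should saturate the cis-disubstituted alkene and reduce the secondary nitro group to the amine without base, and Boc2O traps 12 as it forms, so the silyl ether and the C5 and C8 centres are not touched.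

**Step 9**
Reactants: 13 methyl (1R,2S,3R,6S)-2-[(tert-butoxycarbonyl)amino]-6-(5-phenylpentyl)-3-[(triisopropylsilyl)oxy]cyclohexane-1-carboxylate
Product: 14 (1R,2S,3R,6S)-2-[(tert-butoxycarbonyl)amino]-N-methoxy-N-methyl-6-(5-phenylpentyl)-3-[(triisopropylsilyl)oxy]cyclohexane-1-carboxamide
Conditions: MeNH(OMe)·HCl, i-PrMgCl, THF, −20 → 0 °C
Reagents that add atoms: N,O-dimethylhydroxylamine hydrochloride, CNOC.Cl
Why: Direct ester-to-Weinreb-amide aminolysis by the chloromagnesium amide of N,O-dimethylhydroxylamine; the carbamate sits as its N-magnesium salt, and any epimerisation at the carbonyl-bearing carbon is harmless because that centre becomes sp2 later.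

**Step 10**
Reactants: 14 (1R,2S,3R,6S)-2-[(tert-butoxycarbonyl)amino]-N-methoxy-N-methyl-6-(5-phenylpentyl)-3-[(triisopropylsilyl)oxy]cyclohexane-1-carboxamide
Product: 15 tert-butyl N-[(1S,2R,3S,6R)-2-(2-methoxybuta-2,3-dienoyl)-3-(5-phenylpentyl)-6-[(triisopropylsilyl)oxy]cyclohexyl]carbamate
Conditions: methoxyallene, n-BuLi, THF, −78 → −40 °C; then 14, −78 °C; aq. NH4Cl
Reagents that add atoms: methoxyallene (1-methoxypropa-1,2-diene), COC=C=C
Why: Weinreb ketone synthesis with 1-lithio-1-methoxyallene in excess (one equivalent is consumed by the carbamate N–H): the chelated adduct releases the ketone only on work-up, and the reagent brings in C3 with its methoxy group, C2 and the C2 methyl carbon in one operation.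

**Step 11**
Reactants: 15 tert-butyl N-[(1S,2R,3S,6R)-2-(2-methoxybuta-2,3-dienoyl)-3-(5-phenylpentyl)-6-[(triisopropylsilyl)oxy]cyclohexyl]carbamate
Product: 17 (4aR,5S,8R,8aS)-3-methoxy-2-methyl-5-(5-phenylpentyl)-8-[(triisopropylsilyl)oxy]-4a,5,6,7,8,8a-hexahydroquinolin-4(1H)-one, via amino allenyl ketone 16 (not isolated)
Conditions: CF3CO2H, CH2Cl2, 0 °C; then Et3N, CH2Cl2, 0 °C → rt
Reagents that add atoms: none
Why: Acidolysis of the Boc group frees the amine, which after neutralisation should add to the central allene carbon (β to the ketone) in a 6-endo intramolecular aza-Michael addition, and proton shift to the terminal CH2 gives the vinylogous amide with N1–C2 formed and ring A closed; this closure is preferred to a base-mediated aldol condensation of an N-acetyl ketone, where a saturated β-acylamino ketone would tend to lose the amide by β-elimination.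

**Step 12**
Reactants: 17 (4aR,5S,8R,8aS)-3-methoxy-2-methyl-5-(5-phenylpentyl)-8-[(triisopropylsilyl)oxy]-4a,5,6,7,8,8a-hexahydroquinolin-4(1H)-one
Product: 18 (5S,8R)-3-methoxy-2-methyl-5-(5-phenylpentyl)-8-[(triisopropylsilyl)oxy]-5,6,7,8-tetrahydroquinolin-4(1H)-one
Conditions: DDQ (1.05 equiv), 1,4-dioxane, rt → 60 °C
Reagents that add atoms: none
Why: Quinone dehydrogenation: DDQ should abstract hydride from C8a (α to nitrogen, allylic in the dienol tautomer) and loss of the C4a proton gives the aromatic 4-pyridone, which erases C4a and C8a while one equivalent of oxidant leaves C5 and C8 alone.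

**Step 13**
Reactants: 18 (5S,8R)-3-methoxy-2-methyl-5-(5-phenylpentyl)-8-[(triisopropylsilyl)oxy]-5,6,7,8-tetrahydroquinolin-4(1H)-one
Product: 19 (5S,8R)-8-hydroxy-3-methoxy-2-methyl-5-(5-phenylpentyl)-5,6,7,8-tetrahydroquinolin-4(1H)-one
Conditions: Bu4NF, THF, 0 °C → rt
Reagents that add atoms: none
Why: Fluoride-mediated desilylation of the secondary triisopropylsilyl ether under neutral to mildly basic conditions should free the C8 alcohol without ionising the pyridylic C8–O bond, so C5 and C8 keep their configuration.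

**Compound list**
1 | prop-2-yn-1-ol | C#CCO | starting material
2 | (6-bromohexyl)benzene | BrCCCCCCc1ccccc1 | starting material
3 | lithium 3-lithioprop-2-yn-1-olate (dilithiated propargyl alcohol) | [Li]C#CCO[Li] | intermediate
4 | 9-phenylnon-2-yn-1-ol | OCC#CCCCCCCc1ccccc1 | intermediate
5 | (Z)-9-phenylnon-2-en-1-ol | OC/C=C\CCCCCCc1ccccc1 | intermediate
6 | (Z)-9-phenylnon-2-enal | O=C/C=C\CCCCCCc1ccccc1 | intermediate
7 | triisopropyl{[(1E,3E)-9-phenylnona-1,3-dien-1-yl]oxy}silane | CC(C)[Si](C(C)C)(C(C)C)O/C=C/C=C/CCCCCc1ccccc1 | intermediate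
8 | methyl acrylate | C=CC(=O)OC | starting material
9 | methyl 2-iodo-3-nitropropanoate (racemic) | COC(=O)C(I)C[N+](=O)[O-] | intermediate
10 | methyl (E)-3-nitroacrylate | COC(=O)/C=C/[N+](=O)[O-] | intermediate
11 | methyl (1R,2S,5R,6S)-6-nitro-2-(5-phenylpentyl)-5-[(triisopropylsilyl)oxy]cyclohex-3-ene-1-carboxylate | COC(=O)[C@@H]1[C@@H](CCCCCc2ccccc2)C=C[C@@H](O[Si](C(C)C)(C(C)C)C(C)C)[C@H]1[N+](=O)[O-] | intermediate
12 | methyl (1R,2S,3R,6S)-2-amino-6-(5-phenylpentyl)-3-[(triisopropylsilyl)oxy]cyclohexane-1-carboxylate | COC(=O)[C@@H]1[C@@H](CCCCCc2ccccc2)CC[C@@H](O[Si](C(C)C)(C(C)C)C(C)C)[C@H]1N | intermediate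
13 | methyl (1R,2S,3R,6S)-2-[(tert-butoxycarbonyl)amino]-6-(5-phenylpentyl)-3-[(triisopropylsilyl)oxy]cyclohexane-1-carboxylate | COC(=O)[C@@H]1[C@@H](CCCCCc2ccccc2)CC[C@@H](O[Si](C(C)C)(C(C)C)C(C)C)[C@H]1NC(=O)OC(C)(C)C | intermediate
14 | (1R,2S,3R,6S)-2-[(tert-butoxycarbonyl)amino]-N-methoxy-N-methyl-6-(5-phenylpentyl)-3-[(triisopropylsilyl)oxy]cyclohexane-1-carboxamide | CON(C)C(=O)[C@@H]1[C@@H](CCCCCc2ccccc2)CC[C@@H](O[Si](C(C)C)(C(C)C)C(C)C)[C@H]1NC(=O)OC(C)(C)C | intermediate
15 | tert-butyl N-[(1S,2R,3S,6R)-2-(2-methoxybuta-2,3-dienoyl)-3-(5-phenylpentyl)-6-[(triisopropylsilyl)oxy]cyclohexyl]carbamate | C=C=C(OC)C(=O)[C@@H]1[C@@H](CCCCCc2ccccc2)CC[C@@H](O[Si](C(C)C)(C(C)C)C(C)C)[C@H]1NC(=O)OC(C)(C)C | intermediate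
16 | 1-[(1R,2S,3R,6S)-2-amino-6-(5-phenylpentyl)-3-[(triisopropylsilyl)oxy]cyclohexyl]-2-methoxybuta-2,3-dien-1-one | C=C=C(OC)C(=O)[C@@H]1[C@@H](CCCCCc2ccccc2)CC[C@@H](O[Si](C(C)C)(C(C)C)C(C)C)[C@H]1N | intermediate
17 | (4aR,5S,8R,8aS)-3-methoxy-2-methyl-5-(5-phenylpentyl)-8-[(triisopropylsilyl)oxy]-4a,5,6,7,8,8a-hexahydroquinolin-4(1H)-one | CC1=C(OC)C(=O)[C@@H]2[C@@H](CCCCCc3ccccc3)CC[C@@H](O[Si](C(C)C)(C(C)C)C(C)C)[C@H]2N1 | intermediate
18 | (5S,8R)-3-methoxy-2-methyl-5-(5-phenylpentyl)-8-[(triisopropylsilyl)oxy]-5,6,7,8-tetrahydroquinolin-4(1H)-one | COc1c(C)[nH]c2c(c1=O)[C@@H](CCCCCc1ccccc1)CC[C@H]2O[Si](C(C)C)(C(C)C)C(C)C | intermediate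
19 | (5S,8R)-8-hydroxy-3-methoxy-2-methyl-5-(5-phenylpentyl)-5,6,7,8-tetrahydroquinolin-4(1H)-one | COc1c(C)[nH]c2c(c1=O)[C@@H](CCCCCc1ccccc1)CC[C@H]2O | target

**Step count**
Total: 13 steps. Longest linear sequence: 11 steps (steps 1–4, then 7–13).

**Steps most likely to fail**

Step 7. The uncatalysed background cycloaddition and weak face discrimination by the squaramide may erode the enantiomeric purity. A low nitro-endo preference would feed material into the diastereomer that leads to the mirror-image product. A stepwise Mukaiyama–Michael addition with silyl transfer, or loss of silanol through a nitronate, may compete. The fallback uses known chemistry and sets out from 7 and 10. These are combined without catalyst (toluene, 0 °C → rt) and the nitro-endo product is separated by chromatography as the racemic cycloadduct F1. Hydrogenation over neutral Raney Ni without Boc2O gives the racemic amine F2. This is resolved by crystallisation with mandelic acid as the mandelate salt F3; the acid enantiomer is to be chosen so that the salt of the (1R,2S,3R,6S)-amine is the less soluble one. Aqueous NaHCO3 liberates the free base, and the route is rejoined at 12, which is treated with Boc2O to give 13.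

Step 10. The lithiated allene may be quenched by the carbamate N–H faster than it adds to the hindered amide. The allenyl ketone may polymerise or be hydrated on work-up, or lose its enol ether during the acidic Boc removal of step 11. The fallback sets out from 14. Methoxymethyllithium (from tributyl(methoxymethyl)stannane and n-BuLi, THF, −78 °C) gives the methoxymethyl ketone F4. Soft-enolisation C-acetylation at the methoxymethylene carbon (MgBr2·OEt2, i-Pr2NEt, 1-acetylbenzotriazole, CH2Cl2) gives the 2-methoxy-1,3-diketone F5. Trifluoroacetic acid followed by Et3N removes the Boc group and lets the amine condense with the acetyl carbonyl, and the route is rejoined at 17.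

Step 12. Enolisation of the vinylogous amide may be too slow for hydride abstraction to proceed, and once the ring is aromatic the oxidant may attack the pyridylic C8–H. The fallback sets out from 17. O-Silylation (Me3SiOTf, Et3N, CH2Cl2, 0 °C) gives the silyloxy dihydropyridine F6, in which C8a–H is the only α-amino, allylic hydrogen. A mild oxidant (tetrachloro-1,4-benzoquinone or activated MnO2, 0 °C → rt) followed by aqueous work-up should aromatise it, and the route is rejoined at 18.

**Further compounds**
F1 | step 7 | racemic methyl 6-nitro-2-(5-phenylpentyl)-5-[(triisopropylsilyl)oxy]cyclohex-3-ene-1-carboxylate, (1R,2S,5R,6S) and (1S,2R,5S,6R) | COC(=O)[C@@H]1[C@@H](CCCCCc2ccccc2)C=C[C@@H](O[Si](C(C)C)(C(C)C)C(C)C)[C@H]1[N+](=O)[O-].COC(=O)[C@H]1[C@H](CCCCCc2ccccc2)C=C[C@H](O[Si](C(C)C)(C(C)C)C(C)C)[C@@H]1[N+](=O)[O-]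
F2 | step 7 | racemic methyl 2-amino-6-(5-phenylpentyl)-3-[(triisopropylsilyl)oxy]cyclohexane-1-carboxylate, (1R,2S,3R,6S) and (1S,2R,3S,6R) | COC(=O)[C@@H]1[C@@H](CCCCCc2ccccc2)CC[C@@H](O[Si](C(C)C)(C(C)C)C(C)C)[C@H]1N.COC(=O)[C@H]1[C@H](CCCCCc2ccccc2)CC[C@H](O[Si](C(C)C)(C(C)C)C(C)C)[C@@H]1N
F3 | step 7 | mandelate salt of methyl (1R,2S,3R,6S)-2-amino-6-(5-phenylpentyl)-3-[(triisopropylsilyl)oxy]cyclohexane-1-carboxylate (one mandelate enantiomer, its stereochemistry not shown) | COC(=O)[C@@H]1[C@@H](CCCCCc2ccccc2)CC[C@@H](O[Si](C(C)C)(C(C)C)C(C)C)[C@H]1[NH3+].OC(C([O-])=O)c1ccccc1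
F4 | step 10 | tert-butyl N-[(1S,2R,3S,6R)-2-(2-methoxyacetyl)-3-(5-phenylpentyl)-6-[(triisopropylsilyl)oxy]cyclohexyl]carbamate | COCC(=O)[C@@H]1[C@@H](CCCCCc2ccccc2)CC[C@@H](O[Si](C(C)C)(C(C)C)C(C)C)[C@H]1NC(=O)OC(C)(C)C
F5 | step 10 | tert-butyl N-[(1S,2R,3S,6R)-2-(2-methoxy-3-oxobutanoyl)-3-(5-phenylpentyl)-6-[(triisopropylsilyl)oxy]cyclohexyl]carbamate (both configurations at the methoxy-bearing carbon) | CC(=O)C(OC)C(=O)[C@@H]1[C@@H](CCCCCc2ccccc2)CC[C@@H](O[Si](C(C)C)(C(C)C)C(C)C)[C@H]1NC(=O)OC(C)(C)C
F6 | step 12 | (5S,8R,8aS)-3-methoxy-2-methyl-5-(5-phenylpentyl)-8-[(triisopropylsilyl)oxy]-4-[(trimethylsilyl)oxy]-1,5,6,7,8,8a-hexahydroquinoline | CC1=C(OC)C(O[Si](C)(C)C)=C2[C@@H](CCCCCc3ccccc3)CC[C@@H](O[Si](C(C)C)(C(C)C)C(C)C)[C@H]2N1
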